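Early in a flask, G made from J has had little time to go on to Z or D, so its share among G, Z and D (the selectivity) stands near whole. Late in a hot flask, G sits on a plateau where making balances loss (a quasi-steady state), and the share falls as lifetime over run time. One quantity joins the two ends.

| flask | J | E | temperature | remark | time |
|---|---|---|---|---|---|
| Tuesday's | 0.036 M | 6.5 mM (held) | 75 °C | run made earlier |  |
| Monday's | 0.24 M | 6.5 mM (held) | 100 °C | run made earlier |  |
| elm | 0.030 M | 6.5 mM (held) | 95 °C |  | 5.0 min |
| ash | 0.040 M | 6.5 mM (held) | 120 °C |  | 5.0 min |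
| oak | 0.20 M | 6.5 mM (held) | 80 °C |  | 5.0 min |
| alder | 0.060 M | 6.5 mM (held) | 110 °C |  | 5.0 min |
| maple | 0.12 M | 6.5 mM (held) | 80 °C |  | 5.0 min |

1. the flasks put in order of share of G in all that became G or Z or D, best first, at 5.0 min (elm / ash / oak / alder / maple)
2. the share of G in all that became G or Z or D of the flask you put first, at 5.0 min
3. the share of G in all that became G or Z or D of the flask you put last, at 5.0 min

- what is said of G includes Q
- Q is a solid; its amount is given per volume of the solution
- at the start none of L is dissolved
- the numbers in the tables scatter by 1.5 percentage points (one standard deviation)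
- candidate steps: E <-> L; L + G -> Z; G -> D; J + L -> G; Q <-> G; L -> X

Tuesday's run (percent of the J charged)

| time / min | G / % | Z / % |
|---|---|---|
| 0.667 | 5 | 0 |
| 1.33 | 9 | 0 |
| 2.00 | 14 | 1 |
| 2.50 | 16 | 0 |

Monday's run (percent of the J charged)

| time / s | G / % | Z / % |
|---|---|---|
| 10.0 | 3 | 0 |
| 20.0 | 4 | 0 |
| 30.0 | 3 | 0 |
| 60.0 | 6 | 0 |

The first row of Monday's table gives 3% of the J as G after 10.0 s, which is the early slope. The next rows read 4%, 3% and 6%, roughly flat given a scatter of 1.5 percentage points, with a mean of 4.33%. Taking this as a balance of making and loss, the plateau over the early slope gives 14.4 s, the lifetime of G at 100 °C, a rough reading. Tuesday's table, at 75 °C and with a smaller charge of J, still climbs to 16% at 2.50 min, so no plateau has shown there, and this reckoning takes heat to shorten the lifetime.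

Over 5.0 min, Monday's lifetime gives a late share of 4.81%. This reckoning therefore puts elm, at 95 °C, above that figure, and alder and ash below it. Oak and maple, at 80 °C, come first, but for them it gives no figure.

The forecast gives oak > maple > elm > alder > ash, with top 98% and low 62%, on the ground that “Both loss routes should grow with temperature and conversion”. It shares this order, but its low figure stands far above the reckoning here.

The flasks give oak > maple > elm > alder > ash, with top 64.5% and low 1.01%.

    E ⇌ L, rate k1*(csat - [L]) (kL = 0.140 s⁻¹)
    L + G → Z (k = 0.520 L mol⁻¹ s⁻¹, Ea = 75.0 kJ mol⁻¹)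
    G → D (k = 0.00270 s⁻¹, Ea = 104 kJ mol⁻¹)
    J + L → G (k = 0.320 L mol⁻¹ s⁻¹, Ea = 42.0 kJ mol⁻¹)
    Q ⇌ G, rate k5*(cs5 - [G]) while solid is left; crystals form when [G] > cs5 (solubility = 19.0 mM, k = 0.920 s⁻¹)
    L → X (k = 0.00100 s⁻¹, Ea = 96.0 kJ mol⁻¹)
    (constants at 80 °C)

The order stands, while the low end lies 61 points under the forecast. Ash, at 120 °C, gives 1.01%, under the 4.81% reckoned from Monday's lifetime of 14.4 s, a figure that belongs to 100 °C, and ash holds 0.855% as G against 63.6% as D. Elm at 12.3% and alder at 3.05% fall on the reckoned sides. Oak owes its 64.5% to the shortness of its run together with the low solubility of G: without crystals it stands at 49.8%, and left to 50.0 min at 0.214%.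

The runs stem from a simulated flask with constants of no real substance; noise was put on by code.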